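**Plan**

- Ring numbering: C1 carries the chain and an OH, C2=C3 is the alkene, C4 and C5 are the secondary carbinols, C6 is CH2. The cyclohexene with oxygen on C1 and C4 and with C5–O trans to C1–O is the carbocycle of a 2-oxabicyclo[2.2.2]oct-5-en-3-one once a carboxyl carbon on C4 is tied to the C1 oxygen. That bicycle is the endo [4+2] adduct of a 6-alkyl-3-hydroxy-2-pyrone (pyrone C6, C5, C4, C3 = ring C1, C2, C3, C4) and but-3-en-2-one (ring C6, C5).
- Cuts: C4–OH goes back to the C4 ketone and then to a C4 α-hydroxy acid (bridge carbon lost as CO2); C5–OH goes back to C5–acetyl; then the ring bonds C1–C6 and C4–C5 are cut. The pyrone is cut at its ring O–C(=O) bond (2,5-dioxo acid), the acid at C3–C4 (masked glyoxylate plus vinyl ketone) and at the ketone–chain bond, the chain at C11′–C12′.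
- Forward: C17 chain (steps 1–3), open-chain 2,5-dioxo acid (4–7), pyrone ring (8–9), carbocycle as the lactone-bridged bicycle (10), then removal of the bridge and adjustment of the three oxygens (11–16).
- Stereochemistry: the E-alkene comes from Na/NH3; C1, C4 and C5 come from the catalyst-controlled endo cycloaddition; C5–O is kept by retentive Baeyer–Villiger migration; C4 is reset by a substrate-controlled Luche reduction trans to C5–O.

Key step: step 10

Assumption: which pseudoenantiomer of the bifunctional cinchona base (quinine- or quinidine-derived) gives the (1R,4S,8R) endo adduct with a 6-alkyl pyrone is fixed by a test run; compounds 7, 10, 17 and the catalyst are bought.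

**Route**

Step 1
Reactants: 1 hex-1-yne; 2 11-bromoundecan-1-ol
Product: 4 heptadec-12-yn-1-ol, via hex-1-ynyllithium 3 (not isolated)
Conditions: 1 (2.5 equiv), n-BuLi (2.4 equiv), THF, −78 → 0 °C; then DMPU, 2, 0 °C → rt; aq. NH4Cl
Reagents that add atoms: none
Why: SN2 alkylation of a lithium acetylide by a primary bromide in a dipolar cosolvent, in which one equivalent of acetylide only deprotonates the hydroxyl so that no protecting group is needed.

Step 2
Reactants: 4 heptadec-12-yn-1-ol
Product: 5 (E)-heptadec-12-en-1-ol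
Conditions: Na, NH3(l)–THF, −33 °C; then solid NH4Cl
Reagents that add atoms: none
Why: Dissolving-metal reduction of an internal alkyne proceeds through the trans vinyl radical/anion and should give the E-alkene only.

Step 3
Reactants: 5 (E)-heptadec-12-en-1-ol
Product: 6 (E)-17-bromoheptadec-5-ene
Conditions: CBr4, PPh3, CH2Cl2, 0 °C
Reagents that add atoms: tetrabromomethane, BrC(Br)(Br)Br
Why: Appel reaction of a primary alcohol, neutral conditions that leave the alkene untouched.

Step 4
Reactants: 6 (E)-17-bromoheptadec-5-ene; 7 3-chloro-N-methoxy-N-methylpropanamide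
Product: 9 (E)-1-chloroicos-15-en-3-one, via [(E)-heptadec-12-en-1-yl]magnesium bromide 8 (not isolated)
Conditions: Mg, I2 (cat.), THF, 40 °C; then 7, THF, −40 → 0 °C; cold 1 M HCl
Reagents that add atoms: none
Why: Weinreb ketone synthesis, in which the magnesium-chelated tetrahedral adduct survives until the quench so the Grignard reagent adds once, and the β-chloride is carried along as a latent vinyl ketone.

Step 5
Reactants: 9 (E)-1-chloroicos-15-en-3-one; 10 ethyl 1,3-dithiane-2-carboxylate
Product: 12 ethyl 2-[(E)-3-oxoicos-15-en-1-yl]-1,3-dithiane-2-carboxylate, via (E)-icosa-1,15-dien-3-one 11 (not isolated)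
Conditions: 9, Et3N, THF, 0 °C → rt, filter; filtrate added to 10/LiN(SiMe3)2, THF, −78 °C; aq. NH4Cl
Reagents that add atoms: none
Why: Base-induced loss of HCl unveils the vinyl ketone, and the ester- and sulfur-stabilised dithiane anion (a soft glyoxylate acyl-anion equivalent) adds to it in a Michael reaction, which sets the 1,4-relation of the two future carbonyl groups without any need to tell two like esters apart.

Step 6
Reactants: 12 ethyl 2-[(E)-3-oxoicos-15-en-1-yl]-1,3-dithiane-2-carboxylate
Product: 13 ethyl (E)-2,5-dioxodocos-17-enoate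
Conditions: PhI(OCOCF3)2, MeCN–H2O (9:1), 0 °C → rt
Reagents that add atoms: water, O
Why: Oxidative dethioacetalisation with the hypervalent iodine reagent, which attacks sulfur much faster than an isolated disubstituted alkene and releases the α-keto ester.

Step 7
Reactants: 13 ethyl (E)-2,5-dioxodocos-17-enoate
Product: 14 (E)-2,5-dioxodocos-17-enoic acid
Conditions: LiOH (1.1 equiv), THF–H2O, 0 °C, 15 min; cold 1 M HCl to pH 2
Reagents that add atoms: lithium hydroxide, [Li+].[OH-]
Why: Saponification of an α-keto ester is complete within minutes at 0 °C, well before the 1,4-diketone can undergo aldol cyclisation.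

Step 8
Reactants: 14 (E)-2,5-dioxodocos-17-enoic acid
Product: 15 6-[(E)-heptadec-12-en-1-yl]-2-oxo-2H-pyran-3-yl acetate
Conditions: Ac2O, NaOAc, 90 °C
Reagents that add atoms: acetic anhydride, CC(=O)OC(C)=O
Why: Dehydrative enol-lactonisation, in which the α-keto acid is taken to its enol acetate/mixed anhydride and the enol oxygen of the C5 ketone is acylated intramolecularly to the six-membered ring, the same cyclodehydration by which aldaric acids give 3-acetoxy-2-pyrones, while the non-acidic medium disfavours the acid-catalysed Paal–Knorr closure to a furan.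

Step 9
Reactants: 15 6-[(E)-heptadec-12-en-1-yl]-2-oxo-2H-pyran-3-yl acetate
Product: 16 6-[(E)-heptadec-12-en-1-yl]-3-hydroxy-2H-pyran-2-one
Conditions: HCl (1.25 M in MeOH, cat.), MeOH–THF, rt
Reagents that add atoms: none
Why: Acid-catalysed transesterification removes the enol (aryl-type) acetate, and the conjugated pyrone lactone and the chain alkene are stable to dilute acid.

Step 10
Reactants: 16 6-[(E)-heptadec-12-en-1-yl]-3-hydroxy-2H-pyran-2-one; 17 but-3-en-2-one
Product: 18 (1R,4S,8R)-8-acetyl-1-[(E)-heptadec-12-en-1-yl]-4-hydroxy-2-oxabicyclo[2.2.2]oct-5-en-3-one (endo acetyl, syn to the C5=C6 bridge)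
Conditions: 17 (2 equiv), [3,5-bis(trifluoromethyl)phenyl]thiourea of 9-amino-9-deoxy-epi-quinine or -epi-quinidine (10 mol%; pseudoenantiomer chosen for the 1R,4S,8R adduct), t-BuOMe, 0 °C → rt
Reagents that add atoms: none
Why: The quinuclidine nitrogen deprotonates the 3-hydroxyl, and the 3-oxidopyrone, ion-paired with the ammonium while the thiourea hydrogen-bonds the enone carbonyl, reacts as an electron-rich diene whose C6 attacks the enone β-carbon and whose C3 bonds to the α-carbon (ring bonds C1–C6 and C4–C5), either concerted and asynchronous or as a Michael addition followed by aldol closure. The closest known reaction type is the bifunctional cinchona-base-catalysed Diels–Alder reaction of 3-hydroxy-2-pyrones with enones and other electron-poor alkenes, here applied to a 6-alkyl pyrone that forms a quaternary bridgehead. The one new ring, the six-membered carbocycle, closes by [4+2] cycloaddition (in the stepwise limit by an intermolecular Michael addition and a 6-(enolexo)-exo-trig aldol) and leaves the lactone as the third bridge of the bicyclo[2.2.2] system. The two bridgeheads C1 and C4 are fixed relative to each other by suprafacial addition across the diene and in the absolute sense by the pyrone face that the chiral ion pair leaves open, and C5 is fixed by the endo placement of the acetyl group under the diene, anti to the lactone oxygen on C1. The step needs regio-, endo- and facial selectivity: the first follows from the polarisation of the 3-oxido diene (largest HOMO coefficient at C6, so the acetyl carbon ends next to the hydroxylated bridgehead), the other two from the two-point binding of both partners to the catalyst. The unactivated chain alkene is no dienophile, and the unsubstituted β-carbon of the enone keeps the approach to the substituted C6 terminus open.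

Step 11
Reactants: 18 (1R,4S,8R)-8-acetyl-1-[(E)-heptadec-12-en-1-yl]-4-hydroxy-2-oxabicyclo[2.2.2]oct-5-en-3-one
Product: 19 (1R,4S,8R)-1-[(E)-heptadec-12-en-1-yl]-4-hydroxy-3-oxo-2-oxabicyclo[2.2.2]oct-5-en-8-yl acetate
Conditions: Me3SiOOSiMe3, SnCl4 (0.3 equiv), (±)-trans-cyclohexane-1,2-diamine (0.3 equiv), 4 Å MS, CH2Cl2, −20 → 0 °C
Reagents that add atoms: bis(trimethylsilyl) peroxide, C[Si](C)(C)OO[Si](C)(C)C
Why: Baeyer–Villiger oxidation in which the secondary ring carbon migrates in preference to methyl with retention, so the endo acetyl becomes the endo acetate, and the Lewis-acid-activated silyl peroxide is a nucleophilic oxidant that should not epoxidise the chain or ring alkene.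

Step 12
Reactants: 19 (1R,4S,8R)-1-[(E)-heptadec-12-en-1-yl]-4-hydroxy-3-oxo-2-oxabicyclo[2.2.2]oct-5-en-8-yl acetate
Product: 20 (1S,4R,6R)-4-[(E)-heptadec-12-en-1-yl]-1,4,6-trihydroxycyclohex-2-ene-1-carboxylic acid
Conditions: LiOH (5 equiv), THF–H2O, 0 °C → rt; 0.5 M HCl to pH 4 at 0 °C
Reagents that add atoms: lithium hydroxide, [Li+].[OH-]
Why: Saponification of the acetate and of the strained bridging lactone by acyl–oxygen cleavage keeps the configuration at both carbinol carbons and frees the tertiary alcohol and the α-hydroxy acid.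

Step 13
Reactants: 20 (1S,4R,6R)-4-[(E)-heptadec-12-en-1-yl]-1,4,6-trihydroxycyclohex-2-ene-1-carboxylic acid
Product: 22 (1S,4R,6R)-6-[(tert-butyldimethylsilyl)oxy]-4-[(E)-heptadec-12-en-1-yl]-1,4-dihydroxycyclohex-2-ene-1-carboxylic acid, via 6-O-silyl silyl ester 21 (not isolated)
Conditions: TBSCl (3 equiv), imidazole, DMF, rt; then K2CO3, MeOH–THF–H2O, 0 °C; pH 4
Reagents that add atoms: tert-butyldimethylsilyl chloride, CC(C)(C)[Si](C)(C)Cl
Why: The hindered chlorosilane takes the only secondary hydroxyl and the carboxyl group but neither tertiary alcohol, and mild base then hydrolyses the labile silyl ester alone, so the oxygen next to the α-hydroxy acid stays protected and the next oxidation cannot cleave that glycol.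

Step 14
Reactants: 22 (1S,4R,6R)-6-[(tert-butyldimethylsilyl)oxy]-4-[(E)-heptadec-12-en-1-yl]-1,4-dihydroxycyclohex-2-ene-1-carboxylic acid
Product: 23 (4R,6R)-6-[(tert-butyldimethylsilyl)oxy]-4-[(E)-heptadec-12-en-1-yl]-4-hydroxycyclohex-2-en-1-one
Conditions: Pb(OAc)4, CH2Cl2, −20 → 0 °C
Reagents that add atoms: none
Why: Oxidative decarboxylation of an α-hydroxy acid through its cyclic lead ester expels the former lactone carbon as CO2 and leaves the ketone conjugated with the ring alkene.

Step 15
Reactants: 23 (4R,6R)-6-[(tert-butyldimethylsilyl)oxy]-4-[(E)-heptadec-12-en-1-yl]-4-hydroxycyclohex-2-en-1-one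
Product: 24 (1R,4R,5R)-5-[(tert-butyldimethylsilyl)oxy]-1-[(E)-heptadec-12-en-1-yl]cyclohex-2-ene-1,4-diol
Conditions: NaBH4, CeCl3·7H2O, MeOH–CH2Cl2, −78 °C
Reagents that add atoms: none
Why: Luche reduction gives 1,2-reduction only, and axial hydride delivery to the half-chair in which the chain and the silyloxy group are both pseudo-equatorial should give the pseudo-equatorial alcohol, trans to the silyloxy group and cis to the tertiary hydroxyl (4R).

Step 16
Reactants: 24 (1R,4R,5R)-5-[(tert-butyldimethylsilyl)oxy]-1-[(E)-heptadec-12-en-1-yl]cyclohex-2-ene-1,4-diol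
Product: 25 (1R,4R,5R)-1-[(E)-heptadec-12-en-1-yl]cyclohex-2-ene-1,4,5-triol (CNP0317923.1)
Conditions: Bu4NF, THF, 0 °C → rt
Reagents that add atoms: none
Why: Fluoride cleaves the silyl ether under non-acidic conditions, which avoids ionisation of the tertiary allylic alcohol.

**Compound list**

1 | hex-1-yne | CCCCC#C | starting material
2 | 11-bromoundecan-1-ol | OCCCCCCCCCCCBr | starting material
3 | hex-1-ynyllithium | [Li]C#CCCCC | intermediate
4 | heptadec-12-yn-1-ol | CCCCC#CCCCCCCCCCCCO | intermediate
5 | (E)-heptadec-12-en-1-ol | CCCC/C=C/CCCCCCCCCCCO | intermediate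
6 | (E)-17-bromoheptadec-5-ene | CCCC/C=C/CCCCCCCCCCCBr | intermediate
7 | 3-chloro-N-methoxy-N-methylpropanamide | CON(C)C(=O)CCCl | starting material
8 | [(E)-heptadec-12-en-1-yl]magnesium bromide | CCCC/C=C/CCCCCCCCCCC[Mg]Br | intermediate
9 | (E)-1-chloroicos-15-en-3-one | CCCC/C=C/CCCCCCCCCCCC(=O)CCCl | intermediate
10 | ethyl 1,3-dithiane-2-carboxylate | CCOC(=O)C1SCCCS1 | starting material
11 | (E)-icosa-1,15-dien-3-one | CCCC/C=C/CCCCCCCCCCCC(=O)C=C | intermediate
12 | ethyl 2-[(E)-3-oxoicos-15-en-1-yl]-1,3-dithiane-2-carboxylate | CCCC/C=C/CCCCCCCCCCCC(=O)CCC1(SCCCS1)C(=O)OCC | intermediate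
13 | ethyl (E)-2,5-dioxodocos-17-enoate | CCCC/C=C/CCCCCCCCCCCC(=O)CCC(=O)C(=O)OCC | intermediate
14 | (E)-2,5-dioxodocos-17-enoic acid | CCCC/C=C/CCCCCCCCCCCC(=O)CCC(=O)C(=O)O | intermediate
15 | 6-[(E)-heptadec-12-en-1-yl]-2-oxo-2H-pyran-3-yl acetate | CCCC/C=C/CCCCCCCCCCCC1=CC=C(OC(C)=O)C(=O)O1 | intermediate
16 | 6-[(E)-heptadec-12-en-1-yl]-3-hydroxy-2H-pyran-2-one | CCCC/C=C/CCCCCCCCCCCC1=CC=C(O)C(=O)O1 | intermediate
17 | but-3-en-2-one | CC(=O)C=C | starting material
18 | (1R,4S,8R)-8-acetyl-1-[(E)-heptadec-12-en-1-yl]-4-hydroxy-2-oxabicyclo[2.2.2]oct-5-en-3-one | CCCC/C=C/CCCCCCCCCCC[C@]12OC(=O)[C@](O)(C=C1)[C@H](C(C)=O)C2 | intermediate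
19 | (1R,4S,8R)-1-[(E)-heptadec-12-en-1-yl]-4-hydroxy-3-oxo-2-oxabicyclo[2.2.2]oct-5-en-8-yl acetate | CCCC/C=C/CCCCCCCCCCC[C@]12OC(=O)[C@](O)(C=C1)[C@H](OC(C)=O)C2 | intermediate
20 | (1S,4R,6R)-4-[(E)-heptadec-12-en-1-yl]-1,4,6-trihydroxycyclohex-2-ene-1-carboxylic acid | CCCC/C=C/CCCCCCCCCCC[C@]1(O)C=C[C@@](O)(C(=O)O)[C@H](O)C1 | intermediate
21 | tert-butyldimethylsilyl (1S,4R,6R)-6-[(tert-butyldimethylsilyl)oxy]-4-[(E)-heptadec-12-en-1-yl]-1,4-dihydroxycyclohex-2-ene-1-carboxylate | CCCC/C=C/CCCCCCCCCCC[C@]1(O)C=C[C@@](O)(C(=O)O[Si](C)(C)C(C)(C)C)[C@H](O[Si](C)(C)C(C)(C)C)C1 | intermediate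
22 | (1S,4R,6R)-6-[(tert-butyldimethylsilyl)oxy]-4-[(E)-heptadec-12-en-1-yl]-1,4-dihydroxycyclohex-2-ene-1-carboxylic acid | CCCC/C=C/CCCCCCCCCCC[C@]1(O)C=C[C@@](O)(C(=O)O)[C@H](O[Si](C)(C)C(C)(C)C)C1 | intermediate
23 | (4R,6R)-6-[(tert-butyldimethylsilyl)oxy]-4-[(E)-heptadec-12-en-1-yl]-4-hydroxycyclohex-2-en-1-one | CCCC/C=C/CCCCCCCCCCC[C@]1(O)C=CC(=O)[C@H](O[Si](C)(C)C(C)(C)C)C1 | intermediate
24 | (1R,4R,5R)-5-[(tert-butyldimethylsilyl)oxy]-1-[(E)-heptadec-12-en-1-yl]cyclohex-2-ene-1,4-diol | CCCC/C=C/CCCCCCCCCCC[C@]1(O)C=C[C@@H](O)[C@H](O[Si](C)(C)C(C)(C)C)C1 | intermediate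
25 | (1R,4R,5R)-1-[(E)-heptadec-12-en-1-yl]cyclohex-2-ene-1,4,5-triol | CCCC/C=C/CCCCCCCCCCC[C@]1(O)C=C[C@@H](O)[C@H](O)C1 | target

**Step count**

Total step count: 16. Longest linear sequence: 16 steps (1 and 2 to 25); 7, 10 and 17 enter in steps 4, 5 and 10.

**Steps most likely to fail**

Step 10. The alkyl group on the bond-forming C6 terminus may lower the facial discrimination by the catalyst, and retro-aldol/aldol equilibration of the β-hydroxy ketone may erode the endo preference. The fallback gives up catalyst control and takes the stereochemistry from a resolution. It sets out from 16 and 17, which with Et3N (0.3 equiv) in CH2Cl2 at rt (the achiral base-promoted cycloaddition of 3-hydroxy-2-pyrones) should give the racemic endo adduct, that is 18 together with its mirror image (1S,4R,8S)-8-acetyl-1-[(E)-heptadec-12-en-1-yl]-4-hydroxy-2-oxabicyclo[2.2.2]oct-5-en-3-one F1. The two are separated by preparative chromatography on an amylose tris(3,5-dimethylphenylcarbamate) stationary phase, and the route is rejoined at 18.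

Step 8. The cyclodehydration may take the Paal–Knorr course to a furan-2-carboxylic acid, or the 1,4-diketone may close by aldol reaction instead of lactonising. The fallback closes the lactone while the α-keto carbon is still masked, so that neither diversion is possible. It sets out from 12. KOH in EtOH–H2O at 60 °C gives 2-[(E)-3-oxoicos-15-en-1-yl]-1,3-dithiane-2-carboxylic acid F2. Ac2O/NaOAc at 120 °C (enol-lactonisation of a δ-keto acid) gives 9-[(E)-heptadec-12-en-1-yl]-8-oxa-1,5-dithiaspiro[5.5]undec-9-en-7-one F3. HgCl2/CaCO3 in MeCN–H2O at 50 °C then unmasks the 3-oxo lactone, which tautomerises to the hydroxypyrone, and the route is rejoined at 16.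

Step 11. Oxygen insertion into an acyclic methyl ketone is slow, so epoxidation of the chain alkene may compete, or the Lewis acid may open the β-hydroxy ketone by retro-aldol cleavage. The fallback masks the chain alkene and uses a buffered peracid. It sets out from 18. Pyridinium tribromide in CH2Cl2 at −78 °C should add anti to the chain alkene only, because the ring alkene is deactivated by its two oxygenated bridgeheads. This gives (1R,4S,8R)-8-acetyl-1-[(12R,13S)-12,13-dibromoheptadecyl]-4-hydroxy-2-oxabicyclo[2.2.2]oct-5-en-3-one F4, formed together with its 12S,13R diastereomer. mCPBA/NaHCO3 in CH2Cl2 then gives (1R,4S,8R)-1-[(12R,13S)-12,13-dibromoheptadecyl]-4-hydroxy-3-oxo-2-oxabicyclo[2.2.2]oct-5-en-8-yl acetate F5. Zn in AcOH–THF removes the bromine atoms by anti elimination, which restores the E-alkene, and the route is rejoined at 19.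

**Further compounds**

F1 | step 10 | (1S,4R,8S)-8-acetyl-1-[(E)-heptadec-12-en-1-yl]-4-hydroxy-2-oxabicyclo[2.2.2]oct-5-en-3-one | CCCC/C=C/CCCCCCCCCCC[C@@]12OC(=O)[C@@](O)(C=C1)[C@@H](C(C)=O)C2
F2 | step 8 | 2-[(E)-3-oxoicos-15-en-1-yl]-1,3-dithiane-2-carboxylic acid | CCCC/C=C/CCCCCCCCCCCC(=O)CCC1(SCCCS1)C(=O)O
F3 | step 8 | 9-[(E)-heptadec-12-en-1-yl]-8-oxa-1,5-dithiaspiro[5.5]undec-9-en-7-one | CCCC/C=C/CCCCCCCCCCCC1=CCC2(SCCCS2)C(=O)O1
F4 | step 11 | (1R,4S,8R)-8-acetyl-1-[(12R,13S)-12,13-dibromoheptadecyl]-4-hydroxy-2-oxabicyclo[2.2.2]oct-5-en-3-one (formed with its 12S,13R diastereomer) | CCCC[C@H](Br)[C@H](Br)CCCCCCCCCCC[C@]12OC(=O)[C@](O)(C=C1)[C@H](C(C)=O)C2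
F5 | step 11 | (1R,4S,8R)-1-[(12R,13S)-12,13-dibromoheptadecyl]-4-hydroxy-3-oxo-2-oxabicyclo[2.2.2]oct-5-en-8-yl acetate (formed with its 12S,13R diastereomer) | CCCC[C@H](Br)[C@H](Br)CCCCCCCCCCC[C@]12OC(=O)[C@](O)(C=C1)[C@H](OC(C)=O)C2
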